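**Retrosynthetic overview**
1. The target is cut at a single bond, the benzylic CH2–O bond of the ester, which gives eicosanoic acid (1) as the nucleophile and benzyl bromide (2) as the electrophile; both are commercial.
2. Forward: 1 is deprotonated by K2CO3 to potassium eicosanoate (3), which is O-benzylated by 2 in the same flask to give benzyl eicosanoate (4).
3. No ring is formed: the only ring, the benzene ring, arrives intact in 2, and the C20 chain arrives intact in 1.
4. No stereocontrol is needed, because the target has no stereocentre and no double-bond geometry.

Assumption: the target is achiral, so "single enantiomer" is met by the compound itself.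

**Step 1**
Reactants: 1 eicosanoic acid (arachidic acid); 2 benzyl bromide
Product: 4 benzyl eicosanoate, via potassium eicosanoate 3 (not isolated)
Conditions: K2CO3 (1.5 equiv), 2 (1.05 equiv), DMF, 60 °C, 6 h
Reagents that add atoms: none
Why: K2CO3 deprotonates the carboxylic acid to the carboxylate 3, which displaces bromide from the unhindered, activated benzylic carbon of 2 in an SN2 carboxylate O-alkylation in a dipolar aprotic solvent; no stereocentre is present or created.

**Compound list**
1 | eicosanoic acid (arachidic acid) | CCCCCCCCCCCCCCCCCCCC(=O)O | starting material
2 | benzyl bromide ((bromomethyl)benzene) | BrCc1ccccc1 | starting material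
3 | potassium eicosanoate | CCCCCCCCCCCCCCCCCCCC(=O)[O-].[K+] | intermediate
4 | benzyl eicosanoate (eicosanoic acid phenylmethyl ester) | CCCCCCCCCCCCCCCCCCCC(=O)OCc1ccccc1 | target

**Totals and risks**
Total step count: 1. Longest linear sequence: 1 step.

The route has only one step, so step 1 is the only step that can be ranked. Its risks are that the potassium soap 3 of a C20 acid may gel or dissolve poorly in DMF and alkylate slowly or incompletely, and that leftover benzyl bromide is hard to separate from the equally non-polar product.

Fallback for step 1: set out from 1 and form the ester bond at the acyl carbon instead of the benzylic carbon. Treat 1 with N,N'-dicyclohexylcarbodiimide (DCC, C1CCC(CC1)N=C=NC1CCCCC1, 1.1 equiv), purchased benzyl alcohol (OCc1ccccc1, 1.2 equiv) and catalytic 4-(dimethylamino)pyridine (DMAP) in CH2Cl2, 0 °C to room temperature. The acid adds to the carbodiimide to give O-eicosanoyl-N,N'-dicyclohexylisourea F1, which is not isolated. DMAP passes its acyl group on to benzyl alcohol (Steglich esterification), and the route is rejoined at 4. The urea by-product is filtered off and 4 is purified through a short silica plug (hexane/EtOAc) or by recrystallisation.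

**Further compounds**
F1 | step 1 | O-eicosanoyl-N,N'-dicyclohexylisourea | CCCCCCCCCCCCCCCCCCCC(=O)OC(=NC1CCCCC1)NC1CCCCC1
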